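**Retrosynthetic overview**
1. Target 18 ← global O-debenzylation of the tetrabenzyl ether 17; this comes last so the base-sensitive flavanone stereocentre only meets neutral conditions.
2. Flavanone ring C of 17 ← catalytic asymmetric oxa-Michael closure and decarboxylation of alkylidene β-ketoester 15, which comes from the key C–C bond: a Knoevenagel (aldol-type) condensation of aldehyde 10 with β-ketoester 14.
3. Aldehyde 10 ← SNAr diaryl ether formation between 3'-hydroxyflavone 8 and 4-fluorobenzaldehyde; flavone ring C of 8 ← Claisen–Schmidt aldol chalcone 6, then I2/DMSO oxidative cyclisation.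
4. β-Ketoester 14 ← 2',4',6'-trihydroxyacetophenone by 4-O-methylation, mono-benzylation, and O-Boc formation followed by anionic O→C acyl transfer.
5. Ring order: flavone pyranone ring first, diaryl ether second, flavanone ring last.

The thiourea pseudoenantiomer is chosen to give the 2S series; the first run (chiral HPLC/CD) settles the choice.

**Step 1**
Reactants: 1 2',4',6'-trihydroxyacetophenone
Product: 2 1-[2,4-bis(benzyloxy)-6-hydroxyphenyl]ethan-1-one
Conditions: BnBr (2.1 equiv), K2CO3, DMF, rt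
Reagents that add atoms: benzyl bromide BrCc1ccccc1
Why: Williamson ether synthesis in which the last hydroxyl, hydrogen-bonded to the acetyl carbonyl, is the least reactive, so two equivalents stop at the dibenzyl ether.

**Step 2**
Reactants: 3 3,4-dihydroxybenzaldehyde
Product: 4 4-(benzyloxy)-3-hydroxybenzaldehyde
Conditions: BnBr (1.05 equiv), NaHCO3, DMF, 40 °C
Reagents that add atoms: benzyl bromide BrCc1ccccc1
Why: Regioselective Williamson etherification, because only the more acidic 4-OH (para to the formyl group) is ionised by the weak base.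

**Step 3**
Reactants: 4 4-(benzyloxy)-3-hydroxybenzaldehyde
Product: 5 4-(benzyloxy)-3-(methoxymethoxy)benzaldehyde
Conditions: MOMCl, K2CO3, acetone, rt
Reagents that add atoms: chloromethyl methyl ether COCCl
Why: Acetal (MOM) protection of the phenol, stable to the basic aldol step and later removable with acid without touching the benzyl ethers.

**Step 4**
Reactants: 2 1-[2,4-bis(benzyloxy)-6-hydroxyphenyl]ethan-1-one; 5 4-(benzyloxy)-3-(methoxymethoxy)benzaldehyde
Product: 6 (E)-1-[2,4-bis(benzyloxy)-6-hydroxyphenyl]-3-[4-(benzyloxy)-3-(methoxymethoxy)phenyl]prop-2-en-1-one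
Conditions: KOH (50% aq.), EtOH–THF, rt, 48 h
Reagents that add atoms: none
Why: Claisen–Schmidt aldol condensation of the methyl ketone enolate with a non-enolisable aldehyde, with E1cB dehydration giving the conjugated E-chalcone.

**Step 5**
Reactants: 6 (E)-1-[2,4-bis(benzyloxy)-6-hydroxyphenyl]-3-[4-(benzyloxy)-3-(methoxymethoxy)phenyl]prop-2-en-1-one
Product: 8 5,7-bis(benzyloxy)-2-[4-(benzyloxy)-3-hydroxyphenyl]-4H-chromen-4-one, via 3'-O-MOM flavone 7 (not isolated)
Conditions: I2 (10 mol%), DMSO, 130 °C; then 2 M HCl, MeOH–THF, 50 °C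
Reagents that add atoms: none
Why: Oxidative cyclisation of a 2'-hydroxychalcone (oxa-Michael closure, iodination and HI loss, DMSO as terminal oxidant) gives the flavone, and acid methanolysis then cleaves only the MOM acetal.

**Step 6**
Reactants: 8 5,7-bis(benzyloxy)-2-[4-(benzyloxy)-3-hydroxyphenyl]-4H-chromen-4-one; 9 4-fluorobenzaldehyde
Product: 10 4-{2-(benzyloxy)-5-[5,7-bis(benzyloxy)-4-oxo-4H-chromen-2-yl]phenoxy}benzaldehyde
Conditions: K2CO3, DMF, 90 °C
Reagents that add atoms: none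
Why: Nucleophilic aromatic substitution (SNAr) of the para-formyl-activated fluoride by the phenoxide forms the diaryl ether and installs the aldehyde for the flavanone half.

**Step 7**
Reactants: 1 2',4',6'-trihydroxyacetophenone
Product: 11 1-(2,6-dihydroxy-4-methoxyphenyl)ethan-1-one
Conditions: Me2SO4 (1.0 equiv), K2CO3 (1.0 equiv), acetone, rt → reflux
Reagents that add atoms: dimethyl sulfate COS(=O)(=O)OC
Why: Williamson-type O-methylation that favours the unchelated, most acidic 4-OH over the two carbonyl-hydrogen-bonded ortho hydroxyls.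

**Step 8**
Reactants: 11 1-(2,6-dihydroxy-4-methoxyphenyl)ethan-1-one
Product: 12 1-[2-(benzyloxy)-6-hydroxy-4-methoxyphenyl]ethan-1-one
Conditions: BnBr (1.05 equiv), K2CO3, acetone, reflux
Reagents that add atoms: benzyl bromide BrCc1ccccc1
Why: Williamson mono-benzylation of one of two equivalent hydroxyls, after which the remaining one is locked in a hydrogen bond to the carbonyl and resists further alkylation.

**Step 9**
Reactants: 12 1-[2-(benzyloxy)-6-hydroxy-4-methoxyphenyl]ethan-1-one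
Product: 13 2-acetyl-3-(benzyloxy)-5-methoxyphenyl tert-butyl carbonate
Conditions: Boc2O (1.5 equiv), DMAP (10 mol%), CH2Cl2, rt
Reagents that add atoms: di-tert-butyl dicarbonate CC(C)(C)OC(=O)OC(=O)OC(C)(C)C
Why: DMAP-catalysed O-acylation of the phenol places the tert-butoxycarbonyl unit next to the acetyl group for transfer to carbon.

**Step 10**
Reactants: 13 2-acetyl-3-(benzyloxy)-5-methoxyphenyl tert-butyl carbonate
Product: 14 tert-butyl 3-[2-(benzyloxy)-6-hydroxy-4-methoxyphenyl]-3-oxopropanoate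
Conditions: LiN(SiMe3)2 (2.5 equiv), THF, −78 → 0 °C; then cold 1 M HCl
Reagents that add atoms: none
Why: Baker–Venkataraman-type anionic O→C acyl transfer (an intramolecular Claisen condensation through a six-membered transition state), where the aryloxide is the better leaving group and the bulky tert-butyl ester resists lactonisation to a coumarin.

**Step 11**
Reactants: 10 4-{2-(benzyloxy)-5-[5,7-bis(benzyloxy)-4-oxo-4H-chromen-2-yl]phenoxy}benzaldehyde; 14 tert-butyl 3-[2-(benzyloxy)-6-hydroxy-4-methoxyphenyl]-3-oxopropanoate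
Product: 15 tert-butyl 2-[2-(benzyloxy)-6-hydroxy-4-methoxybenzoyl]-3-(4-{2-(benzyloxy)-5-[5,7-bis(benzyloxy)-4-oxo-4H-chromen-2-yl]phenoxy}phenyl)prop-2-enoate (E/Z mixture, used as such)
Conditions: piperidine (20 mol%), AcOH (20 mol%), 4 Å MS, toluene, rt → 40 °C
Reagents that add atoms: none
Why: Knoevenagel condensation (iminium-assisted aldol addition of the β-ketoester, then dehydration) joins the two halves under near-neutral conditions that the flavone tolerates, while the carbonyl-hydrogen-bonded phenol stays uncyclised.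

**Step 12**
Reactants: 15 tert-butyl 2-[2-(benzyloxy)-6-hydroxy-4-methoxybenzoyl]-3-(4-{2-(benzyloxy)-5-[5,7-bis(benzyloxy)-4-oxo-4H-chromen-2-yl]phenoxy}phenyl)prop-2-enoate
Product: 17 (2S)-5-(benzyloxy)-2-(4-{2-(benzyloxy)-5-[5,7-bis(benzyloxy)-4-oxo-4H-chromen-2-yl]phenoxy}phenyl)-7-methoxy-2,3-dihydro-4H-chromen-4-one, via 3-tert-butoxycarbonyl flavanone 16 (not isolated)
Conditions: quinidine- or quinine-derived thiourea [N-(3,5-bis(trifluoromethyl)phenyl)thiourea of the 9-amino-9-deoxy-epi-alkaloid] (10 mol%, the pseudoenantiomer that furnishes the 2S product), toluene, −25 °C; then TsOH·H2O, 80 °C; recrystallise to >99% ee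
Reagents that add atoms: none
Why: Bifunctional-catalyst asymmetric intramolecular oxa-Michael addition, in which the thiourea binds the β-ketoester and the quinuclidine delivers the phenol to one face to set C2 as S; TsOH then quenches the base, cleaves the tert-butyl ester and triggers decarboxylation, removing C3 as a stereocentre without touching C2.

**Step 13**
Reactants: 17 (2S)-5-(benzyloxy)-2-(4-{2-(benzyloxy)-5-[5,7-bis(benzyloxy)-4-oxo-4H-chromen-2-yl]phenoxy}phenyl)-7-methoxy-2,3-dihydro-4H-chromen-4-one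
Product: 18 (2S)-2-{4-[5-(5,7-dihydroxy-4-oxo-4H-chromen-2-yl)-2-hydroxyphenoxy]phenyl}-5-hydroxy-7-methoxy-2,3-dihydro-4H-chromen-4-one (target)
Conditions: H2 (1 atm), 10% Pd/C, THF–MeOH, rt, stopped at full conversion
Reagents that add atoms: none
Why: Catalytic hydrogenolysis removes all four benzyl ethers under neutral conditions, so the flavanone cannot racemise by ring opening and the methyl ether, diaryl ether and flavone stay intact.

**Compound list**
1 | 2',4',6'-trihydroxyacetophenone | CC(=O)c1c(O)cc(O)cc1O | starting material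
2 | 1-[2,4-bis(benzyloxy)-6-hydroxyphenyl]ethan-1-one | CC(=O)c1c(O)cc(OCc2ccccc2)cc1OCc1ccccc1 | intermediate
3 | 3,4-dihydroxybenzaldehyde | O=Cc1ccc(O)c(O)c1 | starting material
4 | 4-(benzyloxy)-3-hydroxybenzaldehyde | O=Cc1ccc(OCc2ccccc2)c(O)c1 | intermediate
5 | 4-(benzyloxy)-3-(methoxymethoxy)benzaldehyde | COCOc1cc(C=O)ccc1OCc1ccccc1 | intermediate
6 | (E)-1-[2,4-bis(benzyloxy)-6-hydroxyphenyl]-3-[4-(benzyloxy)-3-(methoxymethoxy)phenyl]prop-2-en-1-one | COCOc1cc(/C=C/C(=O)c2c(O)cc(OCc3ccccc3)cc2OCc2ccccc2)ccc1OCc1ccccc1 | intermediate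
7 | 5,7-bis(benzyloxy)-2-[4-(benzyloxy)-3-(methoxymethoxy)phenyl]-4H-chromen-4-one | COCOc1cc(-c2cc(=O)c3c(OCc4ccccc4)cc(OCc4ccccc4)cc3o2)ccc1OCc1ccccc1 | intermediate
8 | 5,7-bis(benzyloxy)-2-[4-(benzyloxy)-3-hydroxyphenyl]-4H-chromen-4-one | Oc1cc(-c2cc(=O)c3c(OCc4ccccc4)cc(OCc4ccccc4)cc3o2)ccc1OCc1ccccc1 | intermediate
9 | 4-fluorobenzaldehyde | O=Cc1ccc(F)cc1 | starting material
10 | 4-{2-(benzyloxy)-5-[5,7-bis(benzyloxy)-4-oxo-4H-chromen-2-yl]phenoxy}benzaldehyde | O=Cc1ccc(Oc2cc(-c3cc(=O)c4c(OCc5ccccc5)cc(OCc5ccccc5)cc4o3)ccc2OCc2ccccc2)cc1 | intermediate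
11 | 1-(2,6-dihydroxy-4-methoxyphenyl)ethan-1-one | COc1cc(O)c(C(C)=O)c(O)c1 | intermediate
12 | 1-[2-(benzyloxy)-6-hydroxy-4-methoxyphenyl]ethan-1-one | COc1cc(O)c(C(C)=O)c(OCc2ccccc2)c1 | intermediate
13 | 2-acetyl-3-(benzyloxy)-5-methoxyphenyl tert-butyl carbonate | COc1cc(OC(=O)OC(C)(C)C)c(C(C)=O)c(OCc2ccccc2)c1 | intermediate
14 | tert-butyl 3-[2-(benzyloxy)-6-hydroxy-4-methoxyphenyl]-3-oxopropanoate | COc1cc(O)c(C(=O)CC(=O)OC(C)(C)C)c(OCc2ccccc2)c1 | intermediate
15 | tert-butyl 2-[2-(benzyloxy)-6-hydroxy-4-methoxybenzoyl]-3-(4-{2-(benzyloxy)-5-[5,7-bis(benzyloxy)-4-oxo-4H-chromen-2-yl]phenoxy}phenyl)prop-2-enoate, E/Z mixture (alkene geometry left open) | COc1cc(O)c(C(=O)C(=Cc2ccc(Oc3cc(-c4cc(=O)c5c(OCc6ccccc6)cc(OCc6ccccc6)cc5o4)ccc3OCc3ccccc3)cc2)C(=O)OC(C)(C)C)c(OCc2ccccc2)c1 | intermediate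
16 | tert-butyl (2S)-5-(benzyloxy)-2-(4-{2-(benzyloxy)-5-[5,7-bis(benzyloxy)-4-oxo-4H-chromen-2-yl]phenoxy}phenyl)-7-methoxy-4-oxo-3,4-dihydro-2H-chromene-3-carboxylate, C3 epimers in equilibrium with the enol (C3 left open) | COc1cc(OCc2ccccc2)c2c(c1)O[C@H](c1ccc(Oc3cc(-c4cc(=O)c5c(OCc6ccccc6)cc(OCc6ccccc6)cc5o4)ccc3OCc3ccccc3)cc1)C(C(=O)OC(C)(C)C)C2=O | intermediate
17 | (2S)-5-(benzyloxy)-2-(4-{2-(benzyloxy)-5-[5,7-bis(benzyloxy)-4-oxo-4H-chromen-2-yl]phenoxy}phenyl)-7-methoxy-2,3-dihydro-4H-chromen-4-one | COc1cc(OCc2ccccc2)c2c(c1)O[C@H](c1ccc(Oc3cc(-c4cc(=O)c5c(OCc6ccccc6)cc(OCc6ccccc6)cc5o4)ccc3OCc3ccccc3)cc1)CC2=O | intermediate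
18 | (2S)-2-{4-[5-(5,7-dihydroxy-4-oxo-4H-chromen-2-yl)-2-hydroxyphenoxy]phenyl}-5-hydroxy-7-methoxy-2,3-dihydro-4H-chromen-4-one | COc1cc(O)c2c(c1)O[C@H](c1ccc(Oc3cc(-c4cc(=O)c5c(O)cc(O)cc5o4)ccc3O)cc1)CC2=O | target

**Step count**
Total steps: 13.
Longest linear sequence: 8 steps (steps 2, 3, 4, 5, 6, 11, 12, 13; compound 3 → 18).

**Steps most likely to fail, with fallbacks**

Step 12 (asymmetric oxa-Michael and decarboxylation). The extra ortho benzyloxy group on the phenol ring is outside the usual substrate range, so the ee may be low. Partial loss of the chelated 5-O-benzyl groups under TsOH would be harmless, since step 13 removes them anyway. The fallback sets out from 8 and 12 and comes back at 17, setting the stereocentre by a rhodium-catalysed asymmetric 1,4-addition of an arylboron reagent to a chromone. Phenol 8 is coupled with 4-bromophenylboronic acid (Cu(OAc)2, pyridine, 4 Å MS, CH2Cl2, air) to give 5,7-bis(benzyloxy)-2-[4-(benzyloxy)-3-(4-bromophenoxy)phenyl]-4H-chromen-4-one F1. Borylation (B2pin2, PdCl2(dppf), KOAc, dioxane, 90 °C) then gives the pinacol boronate 5,7-bis(benzyloxy)-2-{4-(benzyloxy)-3-[4-(4,4,5,5-tetramethyl-1,3,2-dioxaborolan-2-yl)phenoxy]phenyl}-4H-chromen-4-one F2. Separately, acetophenone 12 is heated with N,N-dimethylformamide dimethyl acetal to the enaminone (E)-1-[2-(benzyloxy)-6-hydroxy-4-methoxyphenyl]-3-(dimethylamino)prop-2-en-1-one F3, which closes with HCl in CH2Cl2 to 5-(benzyloxy)-7-methoxy-4H-chromen-4-one F4. F2 is added to F4 with [Rh(OH)(cod)]2 and the MeO-F12-BIPHEP enantiomer that gives the 2S product (aq. KOH, toluene, rt) to reach 17. The 2-aryl-substituted flavone unit in F2 is too hindered to accept the aryl group.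

Step 10 (O→C acyl transfer to the β-ketoester). Risks are loss of the Boc group back to 12 or lactonisation to a 4-hydroxycoumarin. The fallback sets out from 12 and comes back at 14, using an intermolecular Claisen-type C-acylation on a protected phenol. Compound 12 is silylated (TBSCl, imidazole, DMF) to 1-[2-(benzyloxy)-6-[(tert-butyldimethylsilyl)oxy]-4-methoxyphenyl]ethan-1-one F5. Its lithium enolate (LiN(SiMe3)2, 2.2 equiv, THF, −78 °C) is acylated with tert-butyl 1H-imidazole-1-carboxylate to tert-butyl 3-[2-(benzyloxy)-6-[(tert-butyldimethylsilyl)oxy]-4-methoxyphenyl]-3-oxopropanoate F6. Buffered desilylation (Bu4NF, AcOH, THF, 0 °C) returns 14.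

Step 13 (global hydrogenolysis). Risks are partial reduction of the flavone C2=C3 bond or hydrogenolysis of the benzylic C2–O bond of the flavanone. The fallback sets out from 17 and comes back at 18 by a non-reductive Lewis-acid debenzylation: BCl3 with pentamethylbenzene as benzyl-cation scavenger, CH2Cl2, −78 °C. At this temperature the non-chelated 7-methyl ether is not cleaved and the flavanone does not open. It makes no new compound: none F0.

**Further compounds**
F1 | step 12 | 5,7-bis(benzyloxy)-2-[4-(benzyloxy)-3-(4-bromophenoxy)phenyl]-4H-chromen-4-one | Brc1ccc(Oc2cc(-c3cc(=O)c4c(OCc5ccccc5)cc(OCc5ccccc5)cc4o3)ccc2OCc2ccccc2)cc1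
F2 | step 12 | 5,7-bis(benzyloxy)-2-{4-(benzyloxy)-3-[4-(4,4,5,5-tetramethyl-1,3,2-dioxaborolan-2-yl)phenoxy]phenyl}-4H-chromen-4-one | CC1(C)OB(c2ccc(Oc3cc(-c4cc(=O)c5c(OCc6ccccc6)cc(OCc6ccccc6)cc5o4)ccc3OCc3ccccc3)cc2)OC1(C)C
F3 | step 12 | (E)-1-[2-(benzyloxy)-6-hydroxy-4-methoxyphenyl]-3-(dimethylamino)prop-2-en-1-one | COc1cc(O)c(C(=O)/C=C/N(C)C)c(OCc2ccccc2)c1
F4 | step 12 | 5-(benzyloxy)-7-methoxy-4H-chromen-4-one | COc1cc(OCc2ccccc2)c2c(=O)ccoc2c1
F5 | step 10 | 1-[2-(benzyloxy)-6-[(tert-butyldimethylsilyl)oxy]-4-methoxyphenyl]ethan-1-one | COc1cc(O[Si](C)(C)C(C)(C)C)c(C(C)=O)c(OCc2ccccc2)c1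
F6 | step 10 | tert-butyl 3-[2-(benzyloxy)-6-[(tert-butyldimethylsilyl)oxy]-4-methoxyphenyl]-3-oxopropanoate | COc1cc(O[Si](C)(C)C(C)(C)C)c(C(=O)CC(=O)OC(C)(C)C)c(OCc2ccccc2)c1
F0 | step 13 | none | none
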